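**Retrosynthetic overview** (drimane locants: ring A = C1–C5 + C10, ring B = C5–C10, C11 = CH2O on C9, C13 = CH2O on C4)

1. The angelate on O13 and the umbelliferyl ether on O11 are attached last (mixed-anhydride esterification, Mitsunobu), after the skeleton is complete.
2. The bicycle comes from one Lewis-acid epoxy-polyene cascade of an acyclic (2R,3R)-epoxy farnesyl tert-butyl carbonate: ring A closes first (C4–C5), ring B second (C9–C10), and the C8 cation is trapped by the carbonate as a temporary 1,3-dioxan-2-one, later removed by methanolysis.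
3. Enabling feature: in ring B the tertiary C8–OH and the C11 oxygen on C9 are 1,3-related (O–C8–C9–C11–O) and both equatorial, with the C8–O bond anti to the C9–C10 bond. This is what anti addition of C10 and an O11-bound carbonate oxygen across an (E)-C8=C9 alkene gives.
4. The C3–OH / C4(CH3)(CH2O) pattern of ring A is an opened epoxide of an (E)-allylic alcohol, so a Sharpless epoxidation sets the absolute configuration of all six stereocentres.
5. The precursor comes from (2E,6E)-farnesol in four steps (Boc carbonate, SeO2 allylic oxidation, asymmetric epoxidation, silylation); the coumarin rings are bought as umbelliferone.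

Key step: step 5

Remark on configuration: the given enantiomer is (3R,4S,5S,8S,9R,10R), antipodal at the ring fusion to drimanes derived from sclareol, so the skeleton is built de novo. With the C10 methyl "up", H5 and H9 are down; C11, the C8 methyl, the C4 methyl and the C3 hydroxyl are up; the C8 oxygen and C13 are down.

Assumption: the L-(+)-tartrate catalyst is taken to convert (E)-2-methylalk-2-en-1-ols into (2S,3S)-epoxy alcohols, so the D-(−)-tartrate is used for the (2R,3R) series needed here.

**Step 1**
Reactants: 1 (2E,6E)-farnesol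
Product: 2 tert-butyl (2E,6E)-3,7,11-trimethyldodeca-2,6,10-trien-1-yl carbonate
Conditions: Boc2O, DMAP (10 mol%), CH2Cl2, 0 °C to rt
Reagents that add atoms: di-tert-butyl dicarbonate, CC(C)(C)OC(=O)OC(=O)OC(C)(C)C
Why: DMAP-catalysed O-acylation of a primary allylic alcohol with Boc2O (carbonate formation) is routine and installs the group that later terminates the cyclization.

**Step 2**
Reactants: 2 tert-butyl farnesyl carbonate
Product: 3 tert-butyl (2E,6E,10E)-12-hydroxy-3,7,11-trimethyldodeca-2,6,10-trien-1-yl carbonate
Conditions: SeO2 (0.3 equiv), t-BuOOH (3 equiv), salicylic acid (0.1 equiv), CH2Cl2, 0 °C to rt, stopped at partial conversion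
Reagents that add atoms: selenium dioxide, O=[Se]=O (transfers the oxygen atom); tert-butyl hydroperoxide, CC(C)(C)OO (reoxidises selenium, net oxygen source)
Why: SeO2-catalysed allylic oxidation (ene reaction then [2,3]-sigmatropic shift) should attack the most electron-rich terminal alkene at its (E)-methyl group, as known for farnesyl esters, and so fixes the E geometry that later defines C4.

**Step 3**
Reactants: 3 12-hydroxyfarnesyl tert-butyl carbonate
Product: 4 tert-butyl (2E,6E)-9-[(2R,3R)-3-(hydroxymethyl)-3-methyloxiran-2-yl]-3,7-dimethylnona-2,6-dien-1-yl carbonate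
Conditions: Ti(OiPr)4 (10 mol%), D-(−)-diisopropyl tartrate (12 mol%), t-BuOOH (2 equiv, anhydrous), 4 Å molecular sieves, CH2Cl2, −20 °C
Reagents that add atoms: tert-butyl hydroperoxide, CC(C)(C)OO
Why: Sharpless asymmetric epoxidation touches only the allylic alcohol alkene, and with the D-(−)-tartrate catalyst should give the (2R,3R)-epoxide, which sets C3 and (after inversion) C4 and with them the absolute configuration of the skeleton.

**Step 4**
Reactants: 4 epoxy alcohol
Product: 5 tert-butyl (2E,6E)-9-[(2R,3R)-3-{[(tert-butyldiphenylsilyl)oxy]methyl}-3-methyloxiran-2-yl]-3,7-dimethylnona-2,6-dien-1-yl carbonate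
Conditions: TBDPSCl, imidazole, CH2Cl2, 0 °C to rt
Reagents that add atoms: tert-butyl(chloro)diphenylsilane, CC(C)(C)[Si](Cl)(c1ccccc1)c1ccccc1
Why: Imidazole-mediated silylation of the primary alcohol gives a bulky, non-participating ether that tolerates the Lewis acid of the next step and leaves the epoxide stereocentres untouched.

**Step 5**
Reactants: 5 epoxy silyl ether carbonate
Product: 7 (3R,4S,5S,8S,9R,10R)-13-(tert-butyldiphenylsilyloxy)-3-hydroxydrimane-8,11-diyl carbonate, via aluminate-bound tert-butoxydioxanylium ion 6 (not isolated)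
Conditions: MeAlCl2 (1.5 equiv, 1 M in hexanes), CH2Cl2 (high dilution), −78 °C; then aq. potassium sodium tartrate
Reagents that add atoms: none
Why: Proposed new method: MeAlCl2 activates the epoxide, the C5=C10 alkene opens it at the tertiary carbon C4 with inversion (ring A, C4–C5 bond, 6-endo at both the epoxide and the alkene), the resulting C10 cation is taken by the C8=C9 alkene (ring B, C9–C10 bond, 6-endo-trig) and the C8 cation is captured by the carbonyl oxygen of the O11 tert-butyl carbonate (temporary ring, O–C8 bond, six-membered, 6-endo at the alkene) to give dioxanylium ion 6, which loses isobutene. The closest known reaction types are Lewis-acid epoxy-polyene cyclizations of epoxyfarnesyl esters, the capture of the C8 cation by the acyl oxygen when farnesyl acetate is cyclized in strong acid, and tert-butyl carbonates as terminating nucleophiles in epoxide-opening cascades and iodocarbonate cyclizations; their combination on an allylic carbonate is the untested part. C3 keeps the epoxide configuration and C4 is inverted so that the (E)-silyloxymethyl group becomes equatorial and the methyl axial; the chair–chair fold of the (E,E)-diene gives the trans ring fusion (C5–H anti to the C10 methyl) and an equatorial C11 on C9; anti addition across C8=C9 places the C8–O bond equatorial and the C8 methyl axial on the face of the C10 methyl. Which of the two mirror-image chair–chair folds is used is dictated by the epoxide, whose C3–O bond must become equatorial, so the enantiomeric purity of 5 is carried into all six stereocentres. The step needs (a) opening at C4 rather than C3 in spite of the withdrawing CH2OSi group, secured by the tertiary versus secondary carbon and by the bulky silyl group that disfavours chelation, and (b) closure of ring B faster than proton loss from the C10 cation, which the neighbouring carbonate carbonyl should secure by assisting attack of the otherwise deactivated C8=C9 alkene. The low temperature is meant to keep the tert-butyl carbonate and the allylic C11–O bond intact until they are used.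

**Step 6**
Reactants: 7 bicyclic cyclic carbonate
Product: 8 (3R,4S,5S,8S,9R,10R)-13-(tert-butyldiphenylsilyloxy)drimane-3,8,11-triol
Conditions: K2CO3 (0.3 equiv), MeOH, rt to 40 °C
Reagents that add atoms: none
Why: Base-catalysed transesterification (methanolysis) removes the temporary carbonate ring as dimethyl carbonate without touching the silyl ether or any stereocentre.

**Step 7**
Reactants: 8 silyloxy triol; 9 umbelliferone (7-hydroxy-2H-chromen-2-one)
Product: 10 (3R,4S,5S,8S,9R,10R)-13-(tert-butyldiphenylsilyloxy)-11-[(2-oxo-2H-chromen-7-yl)oxy]drimane-3,8-diol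
Conditions: PPh3, DIAD, THF, 0 °C to 50 °C
Reagents that add atoms: none
Why: Mitsunobu etherification with the acidic phenol should occur only at the primary C11 hydroxyl, because the neopentyl-type secondary C3 hydroxyl and the tertiary C8 hydroxyl are too hindered to be displaced, and no stereocentre is involved.

**Step 8**
Reactants: 10 silyl-protected aryl ether
Product: 11 (3R,4S,5S,8S,9R,10R)-11-[(2-oxo-2H-chromen-7-yl)oxy]drimane-3,8,13-triol
Conditions: TBAF/AcOH (1:1), THF, rt to 40 °C
Reagents that add atoms: none
Why: Fluoride-mediated desilylation buffered with acetic acid should free the primary C13 hydroxyl without opening the coumarin lactone.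

**Step 9**
Reactants: 11 triol aryl ether; 12 angelic acid ((2Z)-2-methylbut-2-enoic acid)
Product: 14 [(1S,2R,4aR,5R,6S,8aS)-2,6-dihydroxy-1,4a,6-trimethyl-5-{[(2-oxo-2H-chromen-7-yl)oxy]methyl}decahydronaphthalen-1-yl]methyl (2Z)-2-methylbut-2-enoate, via angelic 2,4,6-trichlorobenzoic anhydride 13 (not isolated)
Conditions: 12, 2,4,6-trichlorobenzoyl chloride, Et3N, toluene, rt; then 11, toluene, 75 °C
Reagents that add atoms: none
Why: Acylation with the mixed 2,4,6-trichlorobenzoic anhydride of angelic acid (Yamaguchi-type esterification run without DMAP) is the established way to make angelates without Z to E isomerization, and should select the primary C13 hydroxyl over the hindered secondary C3 and tertiary C8 hydroxyls.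

**Compound list**

1 | (2E,6E)-farnesol | CC(C)=CCC/C(C)=C/CC/C(C)=C/CO | starting material
2 | tert-butyl (2E,6E)-3,7,11-trimethyldodeca-2,6,10-trien-1-yl carbonate | CC(C)=CCC/C(C)=C/CC/C(C)=C/COC(=O)OC(C)(C)C | intermediate
3 | tert-butyl (2E,6E,10E)-12-hydroxy-3,7,11-trimethyldodeca-2,6,10-trien-1-yl carbonate | OC/C(C)=C/CC/C(C)=C/CC/C(C)=C/COC(=O)OC(C)(C)C | intermediate
4 | tert-butyl (2E,6E)-9-[(2R,3R)-3-(hydroxymethyl)-3-methyloxiran-2-yl]-3,7-dimethylnona-2,6-dien-1-yl carbonate | OC[C@@]1(C)O[C@@H]1CC/C(C)=C/CC/C(C)=C/COC(=O)OC(C)(C)C | intermediate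
5 | tert-butyl (2E,6E)-9-[(2R,3R)-3-{[(tert-butyldiphenylsilyl)oxy]methyl}-3-methyloxiran-2-yl]-3,7-dimethylnona-2,6-dien-1-yl carbonate | CC(C)(C)[Si](OC[C@@]1(C)O[C@@H]1CC/C(C)=C/CC/C(C)=C/COC(=O)OC(C)(C)C)(c1ccccc1)c1ccccc1 | intermediate
6 | bicyclic 2-tert-butoxy-1,3-dioxan-2-ylium ion across O8 and O11, zwitterion with the O3-bound methyldichloroaluminate | CC(C)(C)[Si](OC[C@]1(C)[C@H]2CC[C@]3(C)OC(OC(C)(C)C)=[O+]C[C@H]3[C@]2(C)CC[C@H]1O[Al-](C)(Cl)Cl)(c1ccccc1)c1ccccc1 | intermediate
7 | (3R,4S,5S,8S,9R,10R)-13-(tert-butyldiphenylsilyloxy)-3-hydroxydrimane-8,11-diyl carbonate (1,3-dioxan-2-one trans-fused at C8/C9) | CC(C)(C)[Si](OC[C@]1(C)[C@H]2CC[C@]3(C)OC(=O)OC[C@H]3[C@]2(C)CC[C@H]1O)(c1ccccc1)c1ccccc1 | intermediate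
8 | (3R,4S,5S,8S,9R,10R)-13-(tert-butyldiphenylsilyloxy)drimane-3,8,11-triol | CC(C)(C)[Si](OC[C@]1(C)[C@H]2CC[C@](C)(O)[C@@H](CO)[C@]2(C)CC[C@H]1O)(c1ccccc1)c1ccccc1 | intermediate
9 | umbelliferone (7-hydroxy-2H-chromen-2-one) | Oc1ccc2ccc(=O)oc2c1 | starting material
10 | (3R,4S,5S,8S,9R,10R)-13-(tert-butyldiphenylsilyloxy)-11-[(2-oxo-2H-chromen-7-yl)oxy]drimane-3,8-diol | CC(C)(C)[Si](OC[C@]1(C)[C@H]2CC[C@](C)(O)[C@@H](COc3ccc4ccc(=O)oc4c3)[C@]2(C)CC[C@H]1O)(c1ccccc1)c1ccccc1 | intermediate
11 | (3R,4S,5S,8S,9R,10R)-11-[(2-oxo-2H-chromen-7-yl)oxy]drimane-3,8,13-triol | OC[C@]1(C)[C@H]2CC[C@](C)(O)[C@@H](COc3ccc4ccc(=O)oc4c3)[C@]2(C)CC[C@H]1O | intermediate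
12 | angelic acid, (2Z)-2-methylbut-2-enoic acid | C/C=C(/C)C(=O)O | starting material
13 | angelic 2,4,6-trichlorobenzoic anhydride | C/C=C(/C)C(=O)OC(=O)c1c(Cl)cc(Cl)cc1Cl | intermediate
14 | [(1S,2R,4aR,5R,6S,8aS)-2,6-dihydroxy-1,4a,6-trimethyl-5-{[(2-oxo-2H-chromen-7-yl)oxy]methyl}decahydronaphthalen-1-yl]methyl (2Z)-2-methylbut-2-enoate | C/C=C(/C)C(=O)OC[C@]1(C)[C@H]2CC[C@](C)(O)[C@@H](COc3ccc4ccc(=O)oc4c3)[C@]2(C)CC[C@H]1O | target

**Summary**

Total step count: 9. Longest linear sequence: 9 steps from farnesol.

**Steps most likely to fail**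

Step 5 (proposed new method). The cascade may stop after ring A through proton loss from the C10 cation, the tert-butyl group may be lost before the carbonate is needed, or the epoxide may rearrange without the alkene taking part. The fallback uses known chemistry, sets out from 5 and comes back at 8:
- Titanocene-mediated radical cyclization of the epoxypolyene with trivalent titanium (Cp2TiCl2 catalytic, Mn dust, TMSCl, 2,4,6-collidine, THF, rt, mild acidic work-up) should give (3R,4S,5S,9R,10R)-11-(tert-butoxycarbonyloxy)-13-(tert-butyldiphenylsilyloxy)drim-8(12)-en-3-ol F1. C4 is then set by the chair transition state with the bulky silyloxymethyl group equatorial.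
- Epoxidation with mCPBA (NaHCO3, CH2Cl2, 0 °C) from the face opposite the C10 methyl should give the 8,12-spiro-epoxide F2.
- LiAlH4 (THF, 0 °C to rt) should open the epoxide at its CH2 carbon and cleave the carbonate reductively, which gives triol 8.

Step 7. Displacement at the neopentyl-like C11 oxyphosphonium ion may be slow, so that elimination or attack by the neighbouring C8 hydroxyl competes. The fallback sets out from 8 and comes back at 10. It forms the aryl–oxygen bond instead of the alkyl–oxygen bond by palladium-catalysed C–O cross-coupling of the primary alcohol with commercial 7-bromocoumarin (Pd2(dba)3, RockPhos, Cs2CO3, toluene, 90 °C); this makes no new compound (F0).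

Step 9. The angeloyl unit may isomerize to the tigloyl unit during activation, and acylation may spread to the C3 hydroxyl. The fallback sets out from 11 and comes back at 14, building the Z alkene on the molecule:
- Esterification of the primary hydroxyl with 2-[bis(2,2,2-trifluoroethoxy)phosphoryl]propanoic acid (EDC·HCl, DMAP catalytic, CH2Cl2, 0 °C) should give the C13 phosphonopropionate ester F3.
- Still–Gennari olefination with acetaldehyde (KN(SiMe3)2 in excess, 18-crown-6, THF, −78 °C) should then give the (Z)-2-methylbut-2-enoate 14.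

**Further compounds**

F1 | step 5 | (3R,4S,5S,9R,10R)-11-(tert-butoxycarbonyloxy)-13-(tert-butyldiphenylsilyloxy)drim-8(12)-en-3-ol | CC(C)(C)[Si](OC[C@]1(C)[C@H]2CCC(=C)[C@@H](COC(=O)OC(C)(C)C)[C@]2(C)CC[C@H]1O)(c1ccccc1)c1ccccc1
F2 | step 5 | 8,12-spiro-epoxide of F1, epoxide oxygen on the face opposite the C10 methyl | CC(C)(C)[Si](OC[C@]1(C)[C@H]2CC[C@@]3(CO3)[C@@H](COC(=O)OC(C)(C)C)[C@]2(C)CC[C@H]1O)(c1ccccc1)c1ccccc1
F0 | step 7 | none | none
F3 | step 9 | C13 2-[bis(2,2,2-trifluoroethoxy)phosphoryl]propanoate of 11 (both epimers at the phosphonate carbon) | CC(C(=O)OC[C@]1(C)[C@H]2CC[C@](C)(O)[C@@H](COc3ccc4ccc(=O)oc4c3)[C@]2(C)CC[C@H]1O)P(=O)(OCC(F)(F)F)OCC(F)(F)F
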